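**Remark (assumption):** Lignan locants are used: C7/C7' benzylic, C8/C8' ring fusion, C9/C9' methylene, with the hydroxyl on C8'. The target SMILES corresponds to (7S,8R,7'R,8'S), cis ring fusion, both aryl groups exo. (S)-Malic acid, pivaldehyde, syringaldehyde and TIPSCl are taken as commercial.

## Retrosynthetic overview

1. The core is a cis-fused 3,7-dioxabicyclo[3.3.0]octane (ring A: O–C7–C8–C8'–C9'; ring B: O–C7'–C8'–C8–C9). Both oxolanes are taken back to γ-lactones (C9 and C9' at the carboxyl level), giving the 1-hydroxy bis-lactone 11; the endgame is iBu2AlH, then Et3SiH/BF3·OEt2, then desilylation.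
2. Enabling feature: the chain C9'–C8'(OH)–C8–C9 shared by rings A and B is the skeleton of (S)-malic acid. C8' is its α-hydroxy-acid carbon, so it can react as an enolate whose configuration is stored in a temporary tert-butyl dioxolanone ring. C9 is the distal carboxyl, γ to the C7' oxygen.
3. Ring B (key): C7'–C8' by aldol addition of the dioxolanone enolate to aldehyde 2 and O–C9 by lactonization in the same flask, giving spiro-lactone 8.
4. Ring A: C7–C8 by aldol addition of the lactone enolate of 8 to a second molecule of 2, and O–C9' by translactonization onto the dioxolanone carbonyl, which sheds pivaldehyde and frees the 8'-OH, giving 11.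
5. Ring order: temporary dioxolanone (step 2), ring B (step 3), ring A (step 4), both lactones reduced to oxolanes (steps 5 and 6).

Key step: step 3

## Route

**Step 1**
Reactants: 1 syringaldehyde
Product: 2 3,5-dimethoxy-4-(triisopropylsilyloxy)benzaldehyde
Conditions: TIPSCl (1.2 equiv), imidazole (2.5 equiv), DMF, rt
Reagents that add atoms: triisopropylsilyl chloride, CC(C)[Si](Cl)(C(C)C)C(C)C
Why: Imidazole-mediated O-silylation of the phenol gives a silyl ether that should tolerate amide bases, hydride and a Lewis acid at low temperature and that is removed at the end by fluoride without touching the benzylic ring ethers.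

**Step 2**
Reactants: 3 (S)-malic acid; 4 pivaldehyde
Product: 5 2-[(2S,4S)-2-tert-butyl-5-oxo-1,3-dioxolan-4-yl]acetic acid (cis)
Conditions: p-TsOH (cat.), H2SO4 (cat.), pentane, reflux, Dean–Stark; recrystallization
Reagents that add atoms: none
Why: Acid-catalysed acetalization of the α-hydroxy-acid unit under equilibrating conditions should favour the five-membered dioxolanone with tert-butyl and CH2CO2H cis, so the acetal carbon is set by the existing carbinol centre and the cis isomer is purified by crystallization.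

**Step 3**
Reactants: 5 2-[(2S,4S)-2-tert-butyl-5-oxo-1,3-dioxolan-4-yl]acetic acid; 2 3,5-dimethoxy-4-(triisopropylsilyloxy)benzaldehyde
Product: 8 (2S,5R,6R)-2-tert-butyl-6-[3,5-dimethoxy-4-(triisopropylsilyloxy)phenyl]-1,3,7-trioxaspiro[4.4]nonane-4,8-dione, via dilithium enolate 6 (not isolated), via hydroxy acid 7 (not isolated)
Conditions: LiN(SiMe3)2 (2.2 equiv), THF, −78 °C; 2 (1.05 equiv), −78 °C; PPTS (2.3 equiv); DIC (1.2 equiv), DMAP (0.1 equiv), −78 °C → rt
Reagents that add atoms: none
Why: Double deprotonation of 5 gives the carboxylate–dioxolanone enolate 6 (the carboxylate keeps its own α-CH2 from being deprotonated), whose enolate carbon C8' adds to the aldehyde carbon of 2 to form C7'–C8'; after mild protonation the C7' hydroxyl of 7 attacks the carbodiimide-activated carboxyl C9 and forms O–C9. The closest known reaction type is the aldol addition of chiral 2-tert-butyl-1,3-dioxolan-4-one enolates (self-regeneration of stereocentres) followed by a Steglich lactonization. Ring B is closed in the 5-exo-trig mode by acyl substitution, so the C7'–O bond is never broken and C7' cannot be scrambled by ionization. C8' is controlled by the acetal carbon: the aldehyde enters anti to the tert-butyl group, which replaces H by C7' with retention and returns the (S)-malic acid configuration as the quaternary carbinol centre. C7' is controlled by a Zimmerman–Traxler chair with the aryl group equatorial; because the CH2CO2Li arm is cis to the enolate oxygen, the new oxygen ends up syn to that arm, which after ring closure places the aryl group cis to the dioxolanone oxygen (the later 8'-OH) and trans to C9'. The step needs site selectivity of enolization, face selectivity and simple diastereoselection, secured respectively by the carboxylate, the tert-butyl acetal and the cyclic transition state.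

**Step 4**
Reactants: 8 (2S,5R,6R)-2-tert-butyl-6-[3,5-dimethoxy-4-(triisopropylsilyloxy)phenyl]-1,3,7-trioxaspiro[4.4]nonane-4,8-dione; 2 3,5-dimethoxy-4-(triisopropylsilyloxy)benzaldehyde
Product: 11 (1R,2R,5R,6S)-1-hydroxy-2,6-bis[3,5-dimethoxy-4-(triisopropylsilyloxy)phenyl]-3,7-dioxabicyclo[3.3.0]octane-4,8-dione, via lithium enolate 9 (not isolated), via lithium aldolate 10 (not isolated)
Conditions: LiN(SiMe3)2 (1.1 equiv), THF, −78 °C; 2 (1.2 equiv), −78 → −20 °C; AcOH
Reagents that add atoms: none
Why: The lithium enolate aldol addition to the aryl aldehyde is reversible at −20 °C, and only the aldolate that carries the new C7–C8 bond cis to the dioxolanone carbonyl and can place its aryl group on the convex face is able to close ring A by 5-exo-trig acyl substitution at C9' (translactonization of an activated acylal ester), an irreversible event that should fix C8 (cis fusion is the only attainable one) and C7 (exo aryl) while expelling the hemiacetal oxide, which sheds pivaldehyde and uncovers the 8'-OH.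

**Step 5**
Reactants: 11 (1R,2R,5R,6S)-1-hydroxy-2,6-bis[3,5-dimethoxy-4-(triisopropylsilyloxy)phenyl]-3,7-dioxabicyclo[3.3.0]octane-4,8-dione
Product: 12 (1R,2R,5R,6S)-2,6-bis[3,5-dimethoxy-4-(triisopropylsilyloxy)phenyl]-3,7-dioxabicyclo[3.3.0]octane-1,4,8-triol (bis-lactol, anomer mixture at C4 and C8)
Conditions: iBu2AlH (5 equiv), CH2Cl2, −78 °C; KNaC4H4O6 (aq.)
Reagents that add atoms: none
Why: Lactone-to-lactol half-reduction, in which the aluminium hemiacetals are stable at −78 °C until work-up, the tertiary OH only consumes one equivalent of hydride, and no stereocentre of the core is touched.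

**Step 6**
Reactants: 12 (1R,2R,5R,6S)-2,6-bis[3,5-dimethoxy-4-(triisopropylsilyloxy)phenyl]-3,7-dioxabicyclo[3.3.0]octane-1,4,8-triol
Product: 13 (1S,2R,5R,6S)-2,6-bis[3,5-dimethoxy-4-(triisopropylsilyloxy)phenyl]-3,7-dioxabicyclo[3.3.0]octan-1-ol
Conditions: Et3SiH (6 equiv), BF3·OEt2 (3 equiv), CH2Cl2, −78 → −40 °C; NaHCO3 (aq.)
Reagents that add atoms: none
Why: Ionic hydrogenation of lactols, in which BF3 ionizes each anomeric C–OH to a cyclic oxocarbenium ion that Et3SiH reduces to CH2 without opening the rings, the lactol hydroxyls ionizing far more readily at low temperature than the benzylic ring C–O bonds.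

**Step 7**
Reactants: 13 (1S,2R,5R,6S)-2,6-bis[3,5-dimethoxy-4-(triisopropylsilyloxy)phenyl]-3,7-dioxabicyclo[3.3.0]octan-1-ol
Product: 14 8-hydroxysyringaresinol, (1S,2R,5R,6S)-2,6-bis(4-hydroxy-3,5-dimethoxyphenyl)-3,7-dioxabicyclo[3.3.0]octan-1-ol
Conditions: Bu4NF (2.5 equiv), AcOH (2.5 equiv), THF, 0 °C → rt
Reagents that add atoms: none
Why: Fluoride cleavage of the two aryl silyl ethers, buffered with AcOH so that the liberated phenols stay protonated and no para-quinone methide ring opening can epimerize C7 or C7'.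

## Compound list

1 | syringaldehyde (4-hydroxy-3,5-dimethoxybenzaldehyde) | COc1cc(C=O)cc(OC)c1O | starting material
2 | 3,5-dimethoxy-4-(triisopropylsilyloxy)benzaldehyde | COc1cc(C=O)cc(OC)c1O[Si](C(C)C)(C(C)C)C(C)C | intermediate
3 | (S)-malic acid | O[C@@H](CC(=O)O)C(=O)O | starting material
4 | pivaldehyde | CC(C)(C)C=O | starting material
5 | 2-[(2S,4S)-2-tert-butyl-5-oxo-1,3-dioxolan-4-yl]acetic acid (tert-butyl and CH2CO2H cis) | CC(C)(C)[C@H]1O[C@@H](CC(=O)O)C(=O)O1 | intermediate
6 | dilithium 2-[(2S)-2-tert-butyl-5-oxido-1,3-dioxol-4-yl]acetate (enolate–carboxylate of 5) | CC(C)(C)[C@H]1OC(CC(=O)[O-])=C([O-])O1.[Li+].[Li+] | intermediate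
7 | 2-[(2S,4R)-2-tert-butyl-4-{(R)-[3,5-dimethoxy-4-(triisopropylsilyloxy)phenyl](hydroxy)methyl}-5-oxo-1,3-dioxolan-4-yl]acetic acid | CC(C)(C)[C@H]1O[C@](CC(=O)O)([C@H](O)c2cc(OC)c(O[Si](C(C)C)(C(C)C)C(C)C)c(OC)c2)C(=O)O1 | intermediate
8 | (2S,5R,6R)-2-tert-butyl-6-[3,5-dimethoxy-4-(triisopropylsilyloxy)phenyl]-1,3,7-trioxaspiro[4.4]nonane-4,8-dione (aryl cis to the dioxolanone ring oxygen on the lactone ring) | CC(C)(C)[C@H]1O[C@@]2(CC(=O)O[C@@H]2c3cc(OC)c(O[Si](C(C)C)(C(C)C)C(C)C)c(OC)c3)C(=O)O1 | intermediate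
9 | lithium (2S,5R,6R)-2-tert-butyl-6-[3,5-dimethoxy-4-(triisopropylsilyloxy)phenyl]-4-oxo-1,3,7-trioxaspiro[4.4]non-8-en-8-olate (lactone enolate of 8) | CC(C)(C)[C@H]1O[C@@]2(C=C([O-])O[C@@H]2c3cc(OC)c(O[Si](C(C)C)(C(C)C)C(C)C)c(OC)c3)C(=O)O1.[Li+] | intermediate
10 | lithium (S)-[3,5-dimethoxy-4-(triisopropylsilyloxy)phenyl]{(2S,5R,6R,9R)-2-tert-butyl-6-[3,5-dimethoxy-4-(triisopropylsilyloxy)phenyl]-4,8-dioxo-1,3,7-trioxaspiro[4.4]nonan-9-yl}methanolate | CC(C)(C)[C@H]1O[C@@]2([C@@H]([C@H]([O-])c3cc(OC)c(O[Si](C(C)C)(C(C)C)C(C)C)c(OC)c3)C(=O)O[C@@H]2c4cc(OC)c(O[Si](C(C)C)(C(C)C)C(C)C)c(OC)c4)C(=O)O1.[Li+] | intermediate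
11 | (1R,2R,5R,6S)-1-hydroxy-2,6-bis[3,5-dimethoxy-4-(triisopropylsilyloxy)phenyl]-3,7-dioxabicyclo[3.3.0]octane-4,8-dione (cis-fused, both aryl groups exo) | COc1cc([C@H]2OC(=O)[C@]3(O)[C@@H](c4cc(OC)c(O[Si](C(C)C)(C(C)C)C(C)C)c(OC)c4)OC(=O)[C@H]23)cc(OC)c1O[Si](C(C)C)(C(C)C)C(C)C | intermediate
12 | (1R,2R,5R,6S)-2,6-bis[3,5-dimethoxy-4-(triisopropylsilyloxy)phenyl]-3,7-dioxabicyclo[3.3.0]octane-1,4,8-triol (bis-lactol, anomer mixture at C4 and C8) | COc1cc([C@H]2OC(O)[C@]3(O)[C@@H](c4cc(OC)c(O[Si](C(C)C)(C(C)C)C(C)C)c(OC)c4)OC(O)[C@H]23)cc(OC)c1O[Si](C(C)C)(C(C)C)C(C)C | intermediate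
13 | (1S,2R,5R,6S)-2,6-bis[3,5-dimethoxy-4-(triisopropylsilyloxy)phenyl]-3,7-dioxabicyclo[3.3.0]octan-1-ol | COc1cc([C@H]2OC[C@]3(O)[C@@H](c4cc(OC)c(O[Si](C(C)C)(C(C)C)C(C)C)c(OC)c4)OC[C@H]23)cc(OC)c1O[Si](C(C)C)(C(C)C)C(C)C | intermediate
14 | 8-hydroxysyringaresinol, (7S,8R,7'R,8'S); (1S,2R,5R,6S)-2,6-bis(4-hydroxy-3,5-dimethoxyphenyl)-3,7-dioxabicyclo[3.3.0]octan-1-ol | COc1cc([C@H]2OC[C@]3(O)[C@@H](c4cc(OC)c(O)c(OC)c4)OC[C@H]23)cc(OC)c1O | target

## Step count and risks

Total step count: 7. Longest linear sequence: 6 steps (steps 2 to 7, from (S)-malic acid); step 1 is a one-step side branch.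

Steps most likely to fail:

**1. Step 4.** The lactone enolate 9 has the acetal oxygen β to the carbanion and may ring-open by β-elimination before it adds. In addition, the kinetic (chair) aldol addition of a lactone enolate favours the anti adduct, which would lead to the endo aryl group at C7, so the outcome depends on retro-aldol equilibration being faster than loss of material.
Fallback, from 8 back to 11: the dioxolanone is first opened by brief methanolysis (NaOMe cat., MeOH, −20 °C, AcOH quench), which should give methyl (2R,3R)-2-[3,5-dimethoxy-4-(triisopropylsilyloxy)phenyl]-3-hydroxy-5-oxooxolane-3-carboxylate F2 and pivaldehyde. LiN(iPr)2 (2.2 equiv, THF, −78 °C) then makes the dilithium oxide–enolate F3, in which the β-oxygen is an oxide and cannot leave. A Fráter–Seebach-type aldol addition to 2 anti to that oxide, that is cis to the ester, should give the dilithium aldolate F4, which lactonizes onto the methyl ester on warming and gives 11 after AcOH quench.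

**2. Step 3.** Simple diastereoselection at the C7' carbinol carbon may be poor if open or boat transition states compete, and the aldolate may undergo retro-aldol cleavage before the quench.
Fallback, from 5 back to 8: the aldol addition is run as before but worked up after the PPTS quench, and the two hydroxy acids are separated. Acid 7 is closed with DIC/DMAP (retention at C7'). The C7' epimer, 2-[(2S,4R)-2-tert-butyl-4-{(S)-[3,5-dimethoxy-4-(triisopropylsilyloxy)phenyl](hydroxy)methyl}-5-oxo-1,3-dioxolan-4-yl]acetic acid F1, is closed under Mitsunobu conditions (PPh3, DIAD, THF, 0 °C), where the carboxylate displaces the activated benzylic oxygen with inversion. Both epimers then converge on 8.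

**3. Step 6.** The Lewis acid may ionize the electron-rich benzylic C7–O and C7'–O bonds, leading to epimerization or reductive ring opening in competition with the lactol reduction.
Fallback, from 12 back to 13: NaBH4 (MeOH, 0 °C) should reduce the bis-lactol to (1R,2S,3R,4S)-1,4-bis[3,5-dimethoxy-4-(triisopropylsilyloxy)phenyl]-2,3-bis(hydroxymethyl)butane-1,2,4-triol F5. TsCl (2.2 equiv) in pyridine (0 → 40 °C) should sulfonylate only the two primary hydroxyls to give the bis(primary tosylate) F6, which closes both oxolanes in the flask by 5-exo-tet attack of the benzylic hydroxyls on the CH2OTs carbons. The benzylic C–O bonds are not broken, so C7 and C7' are retained and 13 results without any Lewis acid.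

## Further compounds

F1 | step 3 | 2-[(2S,4R)-2-tert-butyl-4-{(S)-[3,5-dimethoxy-4-(triisopropylsilyloxy)phenyl](hydroxy)methyl}-5-oxo-1,3-dioxolan-4-yl]acetic acid | CC(C)(C)[C@H]1O[C@](CC(=O)O)([C@@H](O)c2cc(OC)c(O[Si](C(C)C)(C(C)C)C(C)C)c(OC)c2)C(=O)O1
F2 | step 4 | methyl (2R,3R)-2-[3,5-dimethoxy-4-(triisopropylsilyloxy)phenyl]-3-hydroxy-5-oxooxolane-3-carboxylate | COC(=O)[C@@]1(O)CC(=O)O[C@@H]1c2cc(OC)c(O[Si](C(C)C)(C(C)C)C(C)C)c(OC)c2
F3 | step 4 | dilithium oxide–enolate of F2 | COC(=O)[C@@]1([O-])C=C([O-])O[C@@H]1c2cc(OC)c(O[Si](C(C)C)(C(C)C)C(C)C)c(OC)c2.[Li+].[Li+]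
F4 | step 4 | dilithium aldolate from F3 and 2 (new C7–C8 bond cis to the ester, (S)-carbinolate) | COC(=O)[C@@]1([O-])[C@@H]([C@H]([O-])c2cc(OC)c(O[Si](C(C)C)(C(C)C)C(C)C)c(OC)c2)C(=O)O[C@@H]1c3cc(OC)c(O[Si](C(C)C)(C(C)C)C(C)C)c(OC)c3.[Li+].[Li+]
F5 | step 6 | (1R,2S,3R,4S)-1,4-bis[3,5-dimethoxy-4-(triisopropylsilyloxy)phenyl]-2,3-bis(hydroxymethyl)butane-1,2,4-triol | OC[C@H]([C@H](O)c1cc(OC)c(O[Si](C(C)C)(C(C)C)C(C)C)c(OC)c1)[C@](O)(CO)[C@H](O)c1cc(OC)c(O[Si](C(C)C)(C(C)C)C(C)C)c(OC)c1
F6 | step 6 | bis(primary p-toluenesulfonate) of F5 | Cc1ccc(cc1)S(=O)(=O)OC[C@H]([C@H](O)c2cc(OC)c(O[Si](C(C)C)(C(C)C)C(C)C)c(OC)c2)[C@](O)(COS(=O)(=O)c3ccc(C)cc3)[C@H](O)c4cc(OC)c(O[Si](C(C)C)(C(C)C)C(C)C)c(OC)c4
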